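**Plan**

- Retrosynthesis: the 3'-O–S bond and the benzyl and ketal masks are cut first, then C4–C4a of ring C (intramolecular Friedel–Crafts acylation), then O1–C2 (phenol added to an arylpropiolate), then the C2–C3–C4 chain back to a ring B aldehyde.
- Forward: ring B is differentiated first (4',5'-oxygens as a diphenylmethylene ketal, 3'-oxygen as an allyl ether) and the aldehyde is turned into the ynoate. Ring A is then attached through O1, ring C is closed at C4–C4a, and deallylation, sulfation and hydrogenolysis finish the route.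
- Enabling feature: C4a of ring A sits ortho to O1 and to the C5 oxygen and para to the C7 oxygen, so it is the most electron-rich carbon of a 3,5-dioxygenated aryl ether. Its two ortho carbons are equivalent, so acylation by C4 can give only one flavone.
- Stereochemistry: the target has no stereocentre. The only stereo-element on the way is the Z alkene of the acrylic acid (C4 carboxyl cis to O1), which comes from anti addition of the phenoxide and can equilibrate under the acidic ring closure.

Key step: step 7

Assumption: the target is drawn as the free hydrogen sulfate, so sulfate monoesters 14 and 15 are drawn and named in that neutral form. In practice they would be handled as sodium salts, and the free acid of 15 would be liberated only at the end by brief passage through a cold cation-exchange column in the H+ form.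

**Route**

Step 1
Reactants: 1 3,4,5-trihydroxybenzaldehyde; 2 dichlorodiphenylmethane
Product: 3 7-hydroxy-2,2-diphenyl-1,3-benzodioxole-5-carbaldehyde
Conditions: 2 (1.3 equiv), Ph2O, 175 °C, N2 sweep
Reagents that add atoms: dichlorodiphenylmethane (compound 2), ClC(Cl)(c1ccccc1)c1ccccc1
Why: Ketal formation between a gem-dichloride and a vicinal diphenol (thermal double O-alkylation with loss of HCl) closes the five-membered dioxole on two neighbouring oxygens, and since either adjacent pair of the symmetric triol gives the same compound, one phenol, the future 3'-oxygen, stays free; the reaction type is established for catechol aldehydes and for gallate esters.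

Step 2
Reactants: 3 7-hydroxy-2,2-diphenyl-1,3-benzodioxole-5-carbaldehyde
Product: 4 7-(allyloxy)-2,2-diphenyl-1,3-benzodioxole-5-carbaldehyde
Conditions: allyl bromide, K2CO3, DMF, rt
Reagents that add atoms: allyl bromide, C=CCBr
Why: Williamson ether synthesis on the only free phenol marks the future sulfate position with a group that can later be removed without touching benzyl ethers or the ketal.

Step 3
Reactants: 4 7-(allyloxy)-2,2-diphenyl-1,3-benzodioxole-5-carbaldehyde
Product: 5 4-(allyloxy)-6-(2,2-dibromovinyl)-2,2-diphenyl-1,3-benzodioxole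
Conditions: CBr4 (2 equiv), PPh3 (4 equiv), CH2Cl2, 0 °C
Reagents that add atoms: carbon tetrabromide, BrC(Br)(Br)Br
Why: First stage of the Corey–Fuchs reaction, a Wittig olefination by Ph3P=CBr2 generated in the flask, which runs under neutral conditions that leave the ketal and the allyl ether alone.

Step 4
Reactants: 5 4-(allyloxy)-6-(2,2-dibromovinyl)-2,2-diphenyl-1,3-benzodioxole
Product: 7 methyl 3-[7-(allyloxy)-2,2-diphenyl-1,3-benzodioxol-5-yl]prop-2-ynoate, via lithium acetylide 6 (not isolated)
Conditions: n-BuLi (2.1 equiv), THF, −78 °C; then ClCO2Me, −78 → 0 °C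
Reagents that add atoms: methyl chloroformate, COC(Cl)=O
Why: Second stage of the Corey–Fuchs reaction, in which bromine–lithium exchange, Fritsch–Buttenberg–Wiechell rearrangement and deprotonation give the lithium acetylide, which is C-acylated by the chloroformate at low temperature, where the allyl ether should not be attacked.

Step 5
Reactants: 7 methyl 3-[7-(allyloxy)-2,2-diphenyl-1,3-benzodioxol-5-yl]prop-2-ynoate; 8 3,5-bis(benzyloxy)phenol
Product: 9 methyl (Z)-3-[7-(allyloxy)-2,2-diphenyl-1,3-benzodioxol-5-yl]-3-[3,5-bis(benzyloxy)phenoxy]prop-2-enoate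
Conditions: Cs2CO3 (0.5 equiv), DMF, 60 °C
Reagents that add atoms: 3,5-bis(benzyloxy)phenol (compound 8), Oc1cc(OCc2ccccc2)cc(OCc2ccccc2)c1
Why: Base-mediated oxa-Michael (conjugate) addition of the phenoxide to the ynoate, in which anti protonation places the aryloxy group cis to the ester (Z), the isomer that also has the bulky aryl group trans to the ester and should therefore be favoured at equilibrium; a caesium phenoxide in DMF should favour O- over C-attack.

Step 6
Reactants: 9 methyl (Z)-3-[7-(allyloxy)-2,2-diphenyl-1,3-benzodioxol-5-yl]-3-[3,5-bis(benzyloxy)phenoxy]prop-2-enoate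
Product: 10 (Z)-3-[7-(allyloxy)-2,2-diphenyl-1,3-benzodioxol-5-yl]-3-[3,5-bis(benzyloxy)phenoxy]prop-2-enoic acid
Conditions: LiOH·H2O, THF/MeOH/H2O, rt; then 1 M HCl to pH 4, 0 °C
Reagents that add atoms: lithium hydroxide (hydroxide oxygen), [Li+].[OH-]
Why: Saponification by acyl–oxygen cleavage with hydroxide, the classical way from 3-aryloxycinnamic esters to their acids, run at room temperature so that hydroxide should not add to C3 and expel the aryloxide.

Step 7
Reactants: 10 (Z)-3-[7-(allyloxy)-2,2-diphenyl-1,3-benzodioxol-5-yl]-3-[3,5-bis(benzyloxy)phenoxy]prop-2-enoic acid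
Product: 12 2-[7-(allyloxy)-2,2-diphenyl-1,3-benzodioxol-5-yl]-5,7-bis(benzyloxy)-4H-chromen-4-one, via mixed trifluoroacetic anhydride 11 (not isolated)
Conditions: (CF3CO)2O (2 equiv), CH2Cl2, 0 °C → rt
Reagents that add atoms: none
Why: Trifluoroacetic anhydride turns the acid into mixed anhydride 11, which ionises, helped by the trifluoroacetic acid set free, to an acylium ion stabilised by the 3-aryloxy and 3-aryl donors; the acyl carbon attacks the ortho carbon of the phenoxy ring and loss of a proton restores ring A, forming C4–C4a. The closest known reaction type is the classical acid-mediated cyclisation of 3-aryloxycinnamic acids to flavones, an intramolecular Friedel–Crafts acylation, run here with the anhydride activation used for aryloxy acids on electron-rich arenes. Ring C closes as a six-membered ring, exo with respect to the C=O bond attacked (6-exo-trig on the mixed anhydride, 6-exo-dig if the free acylium ion reacts). No stereocentre is formed; the Z geometry needed to bring C4 to ring A comes from step 5, and any E isomer should be funnelled through the Z form by reversible protonation at C2 of the push–pull alkene. Site selectivity is secured because the two ortho carbons of the 3,5-bis(benzyloxy)phenoxy ring are symmetry-equivalent and each is activated by three oxygens (ortho, ortho, para), while the para carbon cannot be reached; the intramolecular acylation should outrun intermolecular trifluoroacetylation, and ring A is deactivated once the carbonyl is attached. The benzyl ethers, the allyl ether and the ketal should tolerate the anhydrous acid at this temperature.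

Step 8
Reactants: 12 2-[7-(allyloxy)-2,2-diphenyl-1,3-benzodioxol-5-yl]-5,7-bis(benzyloxy)-4H-chromen-4-one
Product: 13 5,7-bis(benzyloxy)-2-(7-hydroxy-2,2-diphenyl-1,3-benzodioxol-5-yl)-4H-chromen-4-one
Conditions: Pd(PPh3)4 (5 mol %), morpholine, THF, rt
Reagents that add atoms: none
Why: Tsuji–Trost-type deallylation, in which zerovalent palladium ionises the allyl aryl ether to a π-allyl complex and the phenoxide and morpholine captures the allyl group, while benzyl ethers, ketal and chromone are inert.

Step 9
Reactants: 13 5,7-bis(benzyloxy)-2-(7-hydroxy-2,2-diphenyl-1,3-benzodioxol-5-yl)-4H-chromen-4-one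
Product: 14 6-[5,7-bis(benzyloxy)-4-oxo-4H-chromen-2-yl]-2,2-diphenyl-1,3-benzodioxol-4-yl hydrogen sulfate
Conditions: SO3·pyridine, pyridine, 45 °C; then cation exchange (Na+ form)
Reagents that add atoms: sulfur trioxide–pyridine complex, O=S(=O)([O-])[n+]1ccccc1
Why: O-Sulfation of a phenol by a sulfur trioxide–amine complex, selective because the 3'-hydroxyl is the only free hydroxyl in 13; exchange to the sodium salt removes pyridine, which would otherwise slow the hydrogenolysis that follows.

Step 10
Reactants: 14 6-[5,7-bis(benzyloxy)-4-oxo-4H-chromen-2-yl]-2,2-diphenyl-1,3-benzodioxol-4-yl hydrogen sulfate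
Product: 15 tricetin 3'-sulfate, 5-(5,7-dihydroxy-4-oxo-4H-chromen-2-yl)-2,3-dihydroxyphenyl hydrogen sulfate
Conditions: H2 (1 atm), Pd(OH)2/C, THF/MeOH, rt
Reagents that add atoms: none
Why: Catalytic hydrogenolysis of benzylic C–O bonds should remove both benzyl ethers as toluene and the doubly benzylic ketal as diphenylmethane in one operation, while an aryl sulfate salt and the chromone C2=C3 bond are normally not reduced at 1 atm.

**Compound list**

1 | 3,4,5-trihydroxybenzaldehyde | O=Cc1cc(O)c(O)c(O)c1 | starting material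
2 | dichlorodiphenylmethane | ClC(Cl)(c1ccccc1)c1ccccc1 | starting material
3 | 7-hydroxy-2,2-diphenyl-1,3-benzodioxole-5-carbaldehyde | O=Cc1cc(O)c2OC(c3ccccc3)(c3ccccc3)Oc2c1 | intermediate
4 | 7-(allyloxy)-2,2-diphenyl-1,3-benzodioxole-5-carbaldehyde | O=Cc1cc(OCC=C)c2OC(c3ccccc3)(c3ccccc3)Oc2c1 | intermediate
5 | 4-(allyloxy)-6-(2,2-dibromovinyl)-2,2-diphenyl-1,3-benzodioxole | BrC(Br)=Cc1cc(OCC=C)c2OC(c3ccccc3)(c3ccccc3)Oc2c1 | intermediate
6 | lithium acetylide of 4-(allyloxy)-6-ethynyl-2,2-diphenyl-1,3-benzodioxole | [Li]C#Cc1cc(OCC=C)c2OC(c3ccccc3)(c3ccccc3)Oc2c1 | intermediate (not isolated)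
7 | methyl 3-[7-(allyloxy)-2,2-diphenyl-1,3-benzodioxol-5-yl]prop-2-ynoate | COC(=O)C#Cc1cc(OCC=C)c2OC(c3ccccc3)(c3ccccc3)Oc2c1 | intermediate
8 | 3,5-bis(benzyloxy)phenol | Oc1cc(OCc2ccccc2)cc(OCc2ccccc2)c1 | starting material
9 | methyl (Z)-3-[7-(allyloxy)-2,2-diphenyl-1,3-benzodioxol-5-yl]-3-[3,5-bis(benzyloxy)phenoxy]prop-2-enoate | COC(=O)/C=C(\Oc1cc(OCc2ccccc2)cc(OCc2ccccc2)c1)c1cc(OCC=C)c2OC(c3ccccc3)(c3ccccc3)Oc2c1 | intermediate
10 | (Z)-3-[7-(allyloxy)-2,2-diphenyl-1,3-benzodioxol-5-yl]-3-[3,5-bis(benzyloxy)phenoxy]prop-2-enoic acid | OC(=O)/C=C(\Oc1cc(OCc2ccccc2)cc(OCc2ccccc2)c1)c1cc(OCC=C)c2OC(c3ccccc3)(c3ccccc3)Oc2c1 | intermediate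
11 | (Z)-3-[7-(allyloxy)-2,2-diphenyl-1,3-benzodioxol-5-yl]-3-[3,5-bis(benzyloxy)phenoxy]prop-2-enoic trifluoroacetic anhydride | O=C(OC(=O)C(F)(F)F)/C=C(\Oc1cc(OCc2ccccc2)cc(OCc2ccccc2)c1)c1cc(OCC=C)c2OC(c3ccccc3)(c3ccccc3)Oc2c1 | intermediate (not isolated)
12 | 2-[7-(allyloxy)-2,2-diphenyl-1,3-benzodioxol-5-yl]-5,7-bis(benzyloxy)-4H-chromen-4-one | O=c1cc(-c2cc(OCC=C)c3OC(c4ccccc4)(c4ccccc4)Oc3c2)oc2cc(OCc3ccccc3)cc(OCc3ccccc3)c12 | intermediate
13 | 5,7-bis(benzyloxy)-2-(7-hydroxy-2,2-diphenyl-1,3-benzodioxol-5-yl)-4H-chromen-4-one | O=c1cc(-c2cc(O)c3OC(c4ccccc4)(c4ccccc4)Oc3c2)oc2cc(OCc3ccccc3)cc(OCc3ccccc3)c12 | intermediate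
14 | 6-[5,7-bis(benzyloxy)-4-oxo-4H-chromen-2-yl]-2,2-diphenyl-1,3-benzodioxol-4-yl hydrogen sulfate | O=c1cc(-c2cc(OS(=O)(=O)O)c3OC(c4ccccc4)(c4ccccc4)Oc3c2)oc2cc(OCc3ccccc3)cc(OCc3ccccc3)c12 | intermediate
15 | tricetin 3'-sulfate, 5-(5,7-dihydroxy-4-oxo-4H-chromen-2-yl)-2,3-dihydroxyphenyl hydrogen sulfate | O=c1cc(-c2cc(O)c(O)c(OS(=O)(=O)O)c2)oc2cc(O)cc(O)c12 | target

**Step count and risks**

Total step count: 10. Longest linear sequence: 10 steps (1 → 15); phenol 8 is bought and enters at step 5.

Steps most likely to fail: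

1. Step 7 (ring closure at C4–C4a). The electron-rich ring A may be trifluoroacetylated intermolecularly before the mixed anhydride closes, or the acid set free may start to strip the ketal or the 5-benzyl ether, so that the acylation is overtaken by decomposition. The fallback gives up the C4–C4a closure and builds ring C at O1–C2 instead. It sets out from aldehyde 4, which is condensed (Claisen–Schmidt, KOH, EtOH, rt) with purchased 1-[2,4-bis(benzyloxy)-6-hydroxyphenyl]ethanone, CC(=O)c1c(O)cc(OCc2ccccc2)cc1OCc1ccccc1, to give the chalcone (E)-3-[7-(allyloxy)-2,2-diphenyl-1,3-benzodioxol-5-yl]-1-[2,4-bis(benzyloxy)-6-hydroxyphenyl]prop-2-en-1-one F1. Oxidative cyclisation of this 2'-hydroxychalcone with catalytic I2 in DMSO at 120 °C (oxa-Michael closure followed by dehydrogenation) should give flavone 12, where the route is rejoined.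

2. Step 5 (phenol addition to the ynoate). The phenoxide of 8 is ambident, and attack through a ring carbon instead of oxygen would lead towards a 4-arylcoumarin; the addition may also be slow because the ynoate carries an electron-rich aryl group. The fallback replaces the conjugate addition by a copper-mediated C–O coupling. It sets out from ynoate 7, which is hydrobrominated in the anti sense (LiBr, AcOH, MeCN, 70 °C) to methyl (Z)-3-[7-(allyloxy)-2,2-diphenyl-1,3-benzodioxol-5-yl]-3-bromoprop-2-enoate F2. An Ullmann-type vinylic etherification with phenol 8 (CuI, N,N-dimethylglycine, Cs2CO3, dioxane, 90 °C) should proceed at oxygen with retention of the alkene geometry and deliver ester 9, where the route is rejoined.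

3. Step 10 (global hydrogenolysis beside the sulfate). Cleavage of the diphenylmethylene ketal may stall, the chromone C2=C3 bond may be saturated on prolonged exposure, or the sulfate may be lost on the catalyst surface. The fallback carries the sulfate as a neutral diester and removes the ethers by Lewis acid instead of hydrogen. It sets out from phenol 13, which is treated with 2,2,2-trichloroethyl chlorosulfate, ClS(=O)(=O)OCC(Cl)(Cl)Cl, Et3N and DMAP in THF to give 6-[5,7-bis(benzyloxy)-4-oxo-4H-chromen-2-yl]-2,2-diphenyl-1,3-benzodioxol-4-yl 2,2,2-trichloroethyl sulfate F3. BCl3 with pentamethylbenzene in CH2Cl2 at −78 → 0 °C should then cleave both benzyl ethers and the ketal to 5-(5,7-dihydroxy-4-oxo-4H-chromen-2-yl)-2,3-dihydroxyphenyl 2,2,2-trichloroethyl sulfate F4. Reductive removal of the trichloroethyl group with Zn and HCO2NH4 in MeOH should give the sulfate monoester 15, where the route ends.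

**Further compounds**

F1 | step 7 | (E)-3-[7-(allyloxy)-2,2-diphenyl-1,3-benzodioxol-5-yl]-1-[2,4-bis(benzyloxy)-6-hydroxyphenyl]prop-2-en-1-one | O=C(/C=C/c1cc(OCC=C)c2OC(c3ccccc3)(c3ccccc3)Oc2c1)c1c(O)cc(OCc2ccccc2)cc1OCc1ccccc1
F2 | step 5 | methyl (Z)-3-[7-(allyloxy)-2,2-diphenyl-1,3-benzodioxol-5-yl]-3-bromoprop-2-enoate | COC(=O)/C=C(\Br)c1cc(OCC=C)c2OC(c3ccccc3)(c3ccccc3)Oc2c1
F3 | step 10 | 6-[5,7-bis(benzyloxy)-4-oxo-4H-chromen-2-yl]-2,2-diphenyl-1,3-benzodioxol-4-yl 2,2,2-trichloroethyl sulfate | O=c1cc(-c2cc(OS(=O)(=O)OCC(Cl)(Cl)Cl)c3OC(c4ccccc4)(c4ccccc4)Oc3c2)oc2cc(OCc3ccccc3)cc(OCc3ccccc3)c12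
F4 | step 10 | 5-(5,7-dihydroxy-4-oxo-4H-chromen-2-yl)-2,3-dihydroxyphenyl 2,2,2-trichloroethyl sulfate | O=c1cc(-c2cc(O)c(O)c(OS(=O)(=O)OCC(Cl)(Cl)Cl)c2)oc2cc(O)cc(O)c12
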